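**Plan**

- Rings: A is the 5-allyl-2-hydroxyphenyl ring, B the central phenol, C the 3-allyl-4-hydroxyphenyl ring. Ring A atoms: C1 bonded to ring B, C2 bearing oxygen, C5 bearing the allyl group.
- Retrosynthesis first cuts the three O–alkyl bonds of a tri-ether, then the CH2–vinyl bond of the ring A allyl group, leading back to a ring A methyl benzoate with its ester at C5.
- Ring A is then cut through C1–C6 and C2–C3 into methyl coumalate (C3 to C6 plus the ester carbon) and an ethoxyalkyne carried by ring B (C1 and C2). This works because ring A has its oxygen at C2, ortho to the biaryl bond, and its only carbon substituent at C5, para to that oxygen, which is the pattern a 5-carboxylated 2-pyrone and an aryl ynol ether deliver.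
- The alkyne–ring B bond is cut last (Negishi coupling), back to an iodide made from 4-O-methylhonokiol, which supplies rings B and C, their biaryl bond and two allyl groups.
- Forward: rings B and C are bought joined; ring A is built on ring B by cycloaddition and loss of CO2; the ester is turned into the third allyl group; the ethers are cleaved.
- Stereochemistry: the target has no stereocentre and no stereogenic double bond; the two bridgehead centres of the cycloadduct vanish on aromatisation.

Key step: step 4

Assumption: 4-O-methylhonokiol (sold as an isolated natural product), ethoxyacetylene (as a hexane solution) and methyl coumalate are taken as purchased materials.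

**Step 1**
Reactants: 1 4-O-methylhonokiol (3',5-diallyl-4'-methoxybiphenyl-2-ol)
Product: 2 3',5-diallyl-3-iodo-4'-methoxybiphenyl-2-ol (iodine on ring B ortho to the free hydroxyl)
Conditions: NIS (1.05 equiv), TsOH·H2O (10 mol %), MeCN, 0 °C, dark; aq. Na2S2O3
Reagents that add atoms: N-iodosuccinimide, O=C1CCC(=O)N1I
Why: Electrophilic aromatic iodination (NIS activated by catalytic acid) should go to the only open position ortho to the free hydroxyl of ring B, whose para position is blocked by the allyl group, because this phenol ring is far more activated than the anisole ring C and than the isolated terminal alkenes.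

**Step 2**
Reactants: 2 3',5-diallyl-3-iodo-4'-methoxybiphenyl-2-ol
Product: 3 3',5-diallyl-3-iodo-2,4'-dimethoxybiphenyl
Conditions: MeI (1.5 equiv), K2CO3 (2 equiv), DMF, rt
Reagents that add atoms: iodomethane, CI
Why: Williamson ether synthesis of the phenoxide with iodomethane should cap the hydroxyl that would otherwise protonate the zinc acetylide of step 3, and the mild carbonate base leaves the allyl groups and the aryl iodide untouched.

**Step 3**
Reactants: 3 3',5-diallyl-3-iodo-2,4'-dimethoxybiphenyl; 4 ethoxyacetylene
Product: 7 3',5-diallyl-3-(ethoxyethynyl)-2,4'-dimethoxybiphenyl (ring B aryl ynol ether), via lithium ethoxyacetylide 5 (not isolated), via ethoxyethynylzinc chloride 6 (not isolated)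
Conditions: 4 (2 equiv), n-BuLi, THF, −78 °C; ZnCl2, −78 → 0 °C; then 3, Pd(PPh3)4 (5 mol %), THF, rt; aq. NaHCO3 work-up, Et3N-deactivated silica
Reagents that add atoms: none
Why: Negishi coupling: oxidative addition of the aryl iodide to zerovalent palladium, transmetalation from the alkynylzinc chloride and reductive elimination should give the aryl ynol ether at room temperature, well below the temperature at which ethyl ynol ethers lose ethylene, and the allyl groups and methyl ethers take no part.

**Step 4**
Reactants: 7 3',5-diallyl-3-(ethoxyethynyl)-2,4'-dimethoxybiphenyl; 8 methyl coumalate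
Product: 10 methyl 5'-allyl-3'-(3-allyl-4-methoxyphenyl)-6-ethoxy-2'-methoxybiphenyl-3-carboxylate (terphenyl whose ring A is 2-ethoxy-5-(methoxycarbonyl)phenyl), via bridged lactone adduct 9 (not isolated)
Conditions: 8 (1.5 equiv), PhMe (1 M), 4 Å MS, 80 °C, sealed tube, Ar
Reagents that add atoms: none
Why: In an inverse-electron-demand Diels–Alder reaction the electron-rich alkyne of 7 adds across C3 and C6 of the electron-poor pyrone 8 in a single [4+2] event with unequal bond formation, the nucleophilic aryl-bearing alkyne carbon bonding ahead to C6 and the ethoxy-bearing carbon following to C3, to give the bridged lactone 9. Cycloreversion of 9 with loss of CO2 is expected to be fast at the reaction temperature and gives the benzene ring at the correct oxidation level without an oxidant. The closest known reaction type is the cycloaddition of methyl coumalate with ynamines, ketene acetals and alkoxyalkynes, which gives benzoates carrying the heteroatom para to the ester. Ring A closes as a six-membered carbocycle by intermolecular [4+2] cycloaddition, four carbons (C3 to C6) coming from the pyrone and two from the alkyne, and no stereocentre remains because the two bridgehead centres of 9 are lost with the CO2 bridge. The step needs regioselectivity, secured by matched polarity (the ether oxygen pushes electron density onto the aryl-bearing carbon, while C6 is activated both as the β-carbon of the acrylate and as the vinylogous position of the lactone carbonyl), which places the ethoxy group ortho to the biaryl bond and para to the ester. It also needs chemoselectivity over the two allyl groups, which as unactivated alkenes add to a pyrone only at much higher temperature, and holding the bath at 80 °C keeps the ynol ether below the roughly 100 °C at which it fragments to a ketene and ethylene.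

**Step 5**
Reactants: 10 methyl 5'-allyl-3'-(3-allyl-4-methoxyphenyl)-6-ethoxy-2'-methoxybiphenyl-3-carboxylate
Product: 11 [5'-allyl-3'-(3-allyl-4-methoxyphenyl)-6-ethoxy-2'-methoxybiphenyl-3-yl]methanol
Conditions: i-Bu2AlH (2.5 equiv), CH2Cl2, −78 → 0 °C; aq. potassium sodium tartrate (KNaC4H4O6)
Reagents that add atoms: none
Why: Hydride reduction of the aryl ester by i-Bu2AlH should give the benzylic alcohol at low temperature, where terminal alkenes are not hydroaluminated and aryl ethers are inert.

**Step 6**
Reactants: 11 [5'-allyl-3'-(3-allyl-4-methoxyphenyl)-6-ethoxy-2'-methoxybiphenyl-3-yl]methanol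
Product: 12 5'-allyl-3'-(3-allyl-4-methoxyphenyl)-3-(bromomethyl)-6-ethoxy-2'-methoxybiphenyl
Conditions: PBr3 (0.4 equiv), Et2O, 0 °C; cold aq. NaHCO3 wash, used crude
Reagents that add atoms: phosphorus tribromide, BrP(Br)Br
Why: Bromination of a benzylic alcohol with PBr3 (phosphite ester formation, then displacement by bromide) should be fast for this para-alkoxybenzyl alcohol at 0 °C, and the sensitive bromide is carried on without purification.

**Step 7**
Reactants: 12 5'-allyl-3'-(3-allyl-4-methoxyphenyl)-3-(bromomethyl)-6-ethoxy-2'-methoxybiphenyl
Product: 13 3,5'-diallyl-3'-(3-allyl-4-methoxyphenyl)-6-ethoxy-2'-methoxybiphenyl (simonsinol with ring A as ethyl ether, rings B and C as methyl ethers)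
Conditions: CH2=CHMgBr (2.5 equiv), CuI (10 mol %), THF, −20 → 0 °C
Reagents that add atoms: vinylmagnesium bromide, C=C[Mg]Br
Why: Copper-catalysed cross-coupling of a benzylic bromide with a vinyl Grignard reagent should join the CH2 group to the vinyl group through a vinylcopper species faster than any uncatalysed pathway, and the product has no site that excess reagent can attack.

**Step 8**
Reactants: 13 3,5'-diallyl-3'-(3-allyl-4-methoxyphenyl)-6-ethoxy-2'-methoxybiphenyl
Product: 14 simonsinol
Conditions: BBr3 (6 equiv), CH2Cl2, −78 → 0 °C; aq. NaHCO3
Reagents that add atoms: none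
Why: Lewis acid ether cleavage: BBr3 binds each ether oxygen and bromide removes the methyl or ethyl group by SN2, the aryl borates being hydrolysed on work-up to the three phenols, a cleavage that is well precedented for aryl methyl ethers bearing allyl groups when kept cold.

**Compound list**

1 | 4-O-methylhonokiol (3',5-diallyl-4'-methoxybiphenyl-2-ol) | C=CCc1ccc(O)c(-c2ccc(OC)c(CC=C)c2)c1 | starting material
2 | 3',5-diallyl-3-iodo-4'-methoxybiphenyl-2-ol | C=CCc1cc(I)c(O)c(-c2ccc(OC)c(CC=C)c2)c1 | intermediate
3 | 3',5-diallyl-3-iodo-2,4'-dimethoxybiphenyl | C=CCc1cc(I)c(OC)c(-c2ccc(OC)c(CC=C)c2)c1 | intermediate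
4 | ethoxyacetylene | CCOC#C | starting material
5 | lithium ethoxyacetylide | CCOC#C[Li] | intermediate
6 | ethoxyethynylzinc chloride | CCOC#C[Zn]Cl | intermediate
7 | 3',5-diallyl-3-(ethoxyethynyl)-2,4'-dimethoxybiphenyl | CCOC#Cc1cc(CC=C)cc(-c2ccc(OC)c(CC=C)c2)c1OC | intermediate
8 | methyl coumalate (methyl 2-oxo-2H-pyran-5-carboxylate) | COC(=O)c1ccc(=O)oc1 | starting material
9 | methyl 6-(3',5-diallyl-2,4'-dimethoxybiphenyl-3-yl)-5-ethoxy-3-oxo-2-oxabicyclo[2.2.2]octa-5,7-diene-7-carboxylate (racemic, one enantiomer drawn; bridgehead configuration fixed by the bicycle) | O=C1O[C@@H]2C(C(=O)OC)=C[C@H]1C(OCC)=C2c3cc(CC=C)cc(-c4ccc(OC)c(CC=C)c4)c3OC | intermediate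
10 | methyl 5'-allyl-3'-(3-allyl-4-methoxyphenyl)-6-ethoxy-2'-methoxybiphenyl-3-carboxylate | CCOc1ccc(C(=O)OC)cc1-c1cc(CC=C)cc(-c2ccc(OC)c(CC=C)c2)c1OC | intermediate
11 | [5'-allyl-3'-(3-allyl-4-methoxyphenyl)-6-ethoxy-2'-methoxybiphenyl-3-yl]methanol | CCOc1ccc(CO)cc1-c1cc(CC=C)cc(-c2ccc(OC)c(CC=C)c2)c1OC | intermediate
12 | 5'-allyl-3'-(3-allyl-4-methoxyphenyl)-3-(bromomethyl)-6-ethoxy-2'-methoxybiphenyl | CCOc1ccc(CBr)cc1-c1cc(CC=C)cc(-c2ccc(OC)c(CC=C)c2)c1OC | intermediate
13 | 3,5'-diallyl-3'-(3-allyl-4-methoxyphenyl)-6-ethoxy-2'-methoxybiphenyl | CCOc1ccc(CC=C)cc1-c1cc(CC=C)cc(-c2ccc(OC)c(CC=C)c2)c1OC | intermediate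
14 | simonsinol | C=CCc1ccc(O)c(-c2cc(CC=C)cc(-c3ccc(O)c(CC=C)c3)c2O)c1 | target

**Step count**

Total steps: 8. Longest linear sequence: 8 steps (1 to 14).

**Steps most likely to fail**

Step 4. The cycloaddition may be too slow at the temperature the ynol ether tolerates, so that fragmentation of 7 to an arylketene and ethylene, or its hydration by adventitious water, outruns ring formation. The fallback sets out from iodide 3 and comes back at ester 10, bringing ring A in ready-made. Suzuki–Miyaura coupling of 3 with (2-ethoxy-5-(methoxycarbonyl)phenyl)boronic acid (CCOc1ccc(C(=O)OC)cc1B(O)O) under Pd(OAc)2/SPhos, K3PO4, toluene/water, 80 °C should form the ring A–ring B bond directly. The allyl groups and both ethers are inert to these conditions. This fallback makes no compound outside the list (F0).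

Step 3. Transmetalation and coupling at the iodide next to the flanked methoxy group may be slow enough for the zinc acetylide to decompose, and the ynol ether may hydrate to the arylacetic ester during work-up or chromatography. The fallback sets out from iodide 3 and comes back at ynol ether 7, forming the triple bond by elimination under anhydrous basic conditions. Iodine–magnesium exchange on 3 (i-PrMgCl·LiCl, THF, −20 °C) and addition of the arylmagnesium species to 2-ethoxy-N-methoxy-N-methylacetamide should give 1-(3',5-diallyl-2,4'-dimethoxybiphenyl-3-yl)-2-ethoxyethanone F1. Enolisation with KN(SiMe3)2 and trapping with PhNTf2 (THF, −78 °C) should give, through the chelated enolate, the (Z)-enol triflate F2, in which the vinylic hydrogen lies anti to the triflate. KOt-Bu in THF at −78 °C should then eliminate triflate to give 7, which can be taken into step 4 after a non-aqueous filtration.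

Step 8. HBr formed during the cleavage may add across the allyl double bonds or promote cyclisation of the ortho-allylphenol of ring C onto its alkene, while the slower ethyl ether and the flanked ring B methyl ether are still reacting. The fallback sets out from 13 and comes back at 14 by nucleophilic rather than Lewis acid dealkylation. NaSEt (excess) in DMF at 120–130 °C should remove the two methyl groups and the ethyl group by SN2 attack of thiolate on the alkyl carbons, with no acid present. Mild acidification on work-up then frees the three phenols. This fallback makes no compound outside the list (F0).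

**Further compounds**

F0 | step 4 | none | none
F1 | step 3 | 1-(3',5-diallyl-2,4'-dimethoxybiphenyl-3-yl)-2-ethoxyethanone | CCOCC(=O)c1cc(CC=C)cc(-c2ccc(OC)c(CC=C)c2)c1OC
F2 | step 3 | (Z)-1-(3',5-diallyl-2,4'-dimethoxybiphenyl-3-yl)-2-ethoxyvinyl trifluoromethanesulfonate | CCO/C=C(\OS(=O)(=O)C(F)(F)F)c1cc(CC=C)cc(-c2ccc(OC)c(CC=C)c2)c1OC
F0 | step 8 | none | none
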